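## Retrosynthetic overview

- **Numbering and feature (longipinane locants):** C1 ketone, C2=C3 (methyl on C3), bridgeheads C4 and C11, one-carbon bridges C5 (H) and C10 (methyl), C6 (CMe2), C7 (O-isovalerate), C8, C9 (O-senecioate). The plan rests on C10, the quaternary methyl-bearing carbon that belongs both to the cyclobutane C4–C5–C11–C10 and to the seven-membered ring, where it is bonded to oxygenated C9. Its methyl group is read as H• added to a C10=CH2 group, and its bond to C9 as the ring closure.
- **Late disconnections:** C7 ester (isovalerylation) ⇒ C7 carbinol (reduction of the 7-ketone) ⇒ C9–C10 (hydrogen-atom-transfer radical 7-endo closure onto an (E)-β-senecioyloxy enone) ⇒ enol ester (senecioic acid + ynone) ⇒ C10=CH2 (Wittig reaction of a cyclobutanone).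
- **Bicyclic core:** the bicyclo[3.1.1]heptenone is cut at C10–C11 and C4–C5, an intramolecular [2+2] of a vinylketene (C10=C4) with the (E)-alkene C11=C5 of an acyclic dienoic acid. A silyloxy stereocentre at C1, made by asymmetric vinylogous aldol addition, sets the absolute configuration and later becomes the C1 ketone.
- **Ring order:** six-membered ring and cyclobutane together (ketene cycloaddition), seven-membered ring last (radical closure).

Key step: step 15

Assumption: the (R,R)-antipode of the bisphosphoramide catalyst is taken to send the dienolate to the Re face of the enal; if the sense is the opposite, the (S,S)-antipode is used and nothing else changes.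

## Route

Step 1
Reactants: 1 2,2-dimethylpropane-1,3-diol
Product: 2 3-[(tert-butyldimethylsilyl)oxy]-2,2-dimethylpropan-1-ol
Conditions: NaH (1.0 equiv), THF, rt; TBSCl (1.0 equiv), 0 °C → rt
Reagents that add atoms: tert-butylchlorodimethylsilane, CC(C)(C)[Si](C)(C)Cl
Why: O-silylation of the sparingly soluble monosodium alkoxide of the symmetric diol stops after one hydroxyl group (statistical monoprotection), and no stereocentre is involved.

Step 2
Reactants: 2 3-[(tert-butyldimethylsilyl)oxy]-2,2-dimethylpropan-1-ol
Product: 3 3-[(tert-butyldimethylsilyl)oxy]-2,2-dimethylpropanal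
Conditions: Dess–Martin periodinane, NaHCO3, CH2Cl2, 0 °C → rt
Reagents that add atoms: none
Why: Dess–Martin oxidation of a primary neopentyl alcohol gives an aldehyde that has no α-hydrogen and so cannot enolise or self-condense.

Step 3
Reactants: 3 3-[(tert-butyldimethylsilyl)oxy]-2,2-dimethylpropanal; 4 (triphenylphosphoranylidene)acetaldehyde
Product: 5 (2E)-5-[(tert-butyldimethylsilyl)oxy]-4,4-dimethylpent-2-enal
Conditions: toluene, 90 °C
Reagents that add atoms: none
Why: Wittig olefination with the stabilised formylmethylene ylide gives the (E)-enal, the hindered aldehyde needing heat while the conjugated product is less electrophilic, which limits a second homologation.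

Step 4
Reactants: 6 methyl 3-methylbut-2-enoate
Product: 7 tert-butyl[(1-methoxy-3-methylbuta-1,3-dien-1-yl)oxy]dimethylsilane
Conditions: LiN(iPr)2, THF, DMPU, −78 °C; TBSCl, −78 °C → rt
Reagents that add atoms: tert-butylchlorodimethylsilane, CC(C)(C)[Si](C)(C)Cl
Why: γ-deprotonation of the unsaturated ester and O-silylation of the lithium dienolate give the silyl dienol ether (silyl ketene acetal) that serves as the vinylogous nucleophile.

Step 5
Reactants: 5 (2E)-5-[(tert-butyldimethylsilyl)oxy]-4,4-dimethylpent-2-enal; 7 tert-butyl[(1-methoxy-3-methylbuta-1,3-dien-1-yl)oxy]dimethylsilane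
Product: 8 methyl (2E,5R,6E)-9-[(tert-butyldimethylsilyl)oxy]-5-hydroxy-3,8,8-trimethylnona-2,6-dienoate
Conditions: SiCl4 (1.1 equiv), (R,R)-N,N′-bis(3,5-dimethyl-4-oxo-3,5-dihydro-4H-4λ5-dinaphtho[2,1-d:1′,2′-f][1,3,2]diazaphosphepin-4-yl)-N,N′-dimethylpentane-1,5-diamine (5 mol %), iPr2NEt (10 mol %), CH2Cl2, −78 °C; aq. NaHCO3
Reagents that add atoms: none
Why: catalytic enantioselective vinylogous Mukaiyama aldol addition, in which the chiral phosphoramide-bound trichlorosilyl cation activates the enal, the dienolate attacks through its γ-carbon and the catalyst directs it to the Re face of the aldehyde, which sets the (5R) carbinol that becomes C1 and later fixes the absolute configuration of the bicycle.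

Step 6
Reactants: 8 methyl (2E,5R,6E)-9-[(tert-butyldimethylsilyl)oxy]-5-hydroxy-3,8,8-trimethylnona-2,6-dienoate
Product: 9 methyl (2E,5R,6E)-5,9-bis[(tert-butyldimethylsilyl)oxy]-3,8,8-trimethylnona-2,6-dienoate
Conditions: TBSOTf, 2,6-lutidine, CH2Cl2, −78 → 0 °C
Reagents that add atoms: tert-butyldimethylsilyl trifluoromethanesulfonate, CC(C)(C)[Si](C)(C)OS(=O)(=O)C(F)(F)F
Why: silylation of the secondary allylic alcohol with a silyl triflate and a hindered base leaves the carbinol configuration untouched.

Step 7
Reactants: 9 methyl (2E,5R,6E)-5,9-bis[(tert-butyldimethylsilyl)oxy]-3,8,8-trimethylnona-2,6-dienoate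
Product: 10 (2E,5R,6E)-5,9-bis[(tert-butyldimethylsilyl)oxy]-3,8,8-trimethylnona-2,6-dienoic acid
Conditions: LiOH, THF/MeOH/H2O, 40 °C; then HCl to pH 5, 0 °C
Reagents that add atoms: lithium hydroxide, [Li+].[OH-]
Why: saponification of the methyl ester by hydroxide spares both silyl ethers and both alkenes, and the brief mild acidification does not cleave the silyl groups.

Step 8
Reactants: 10 (2E,5R,6E)-5,9-bis[(tert-butyldimethylsilyl)oxy]-3,8,8-trimethylnona-2,6-dienoic acid
Product: 13 4-[(tert-butyldimethylsilyl)oxy]-7-{1-[(tert-butyldimethylsilyl)oxy]-2-methylpropan-2-yl}-2-methylbicyclo[3.1.1]hept-2-en-6-one (silyloxy group syn to the carbonyl bridge; side chain anti to the C2–C4 bridge), via acid chloride 11 (not isolated), via vinylketene 12 (not isolated)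
Conditions: 1-chloro-N,N,2-trimethylprop-1-en-1-amine, CH2Cl2, 0 °C → rt; then slow addition to Et3N, toluene, 110 °C, 0.005 M
Reagents that add atoms: none
Why: intramolecular ketene–alkene [2+2] cycloaddition of a vinylketene formed by γ-dehydrochlorination (the known route from dienoyl chlorides to bicyclo[3.1.1]hept-2-en-6-ones), in which the electrophilic ketene carbon (future C10) bonds to the unhindered internal alkene carbon C11 and not to the neopentyl carbon C5, C4 then closes on C5, the (E)-alkene geometry is carried over suprafacially so that the C5 side chain lies anti to the C1–C3 bridge, and the allylic silyloxy group takes the outside position with its C–H bond anti to the incoming ketene, which places it on the face of the carbonyl bridge and so fixes C4, C5 and C11 in the sense shown (the minor diastereomer would be removed by chromatography).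

Step 9
Reactants: 13 4-[(tert-butyldimethylsilyl)oxy]-7-{1-[(tert-butyldimethylsilyl)oxy]-2-methylpropan-2-yl}-2-methylbicyclo[3.1.1]hept-2-en-6-one; 14 methyltriphenylphosphonium bromide
Product: 15 4-[(tert-butyldimethylsilyl)oxy]-7-{1-[(tert-butyldimethylsilyl)oxy]-2-methylpropan-2-yl}-2-methyl-6-methylidenebicyclo[3.1.1]hept-2-ene
Conditions: KOtBu, THF, 0 → 50 °C
Reagents that add atoms: none
Why: Wittig methylenation of a strained cyclobutanone whose two α-carbons are bridgeheads and cannot enolise, as is used to turn bicyclo[3.1.1]heptan-6-ones into their 6-methylidene derivatives, with no stereocentre changed.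

Step 10
Reactants: 15 4-[(tert-butyldimethylsilyl)oxy]-7-{1-[(tert-butyldimethylsilyl)oxy]-2-methylpropan-2-yl}-2-methyl-6-methylidenebicyclo[3.1.1]hept-2-ene
Product: 16 7-(1-hydroxy-2-methylpropan-2-yl)-4-methyl-6-methylidenebicyclo[3.1.1]hept-3-en-2-ol
Conditions: Bu4NF (3 equiv), THF, 0 °C → rt
Reagents that add atoms: none
Why: fluoride-driven cleavage of both silyl ethers frees the allylic and the neopentyl alcohol, while the three alkenes are inert to fluoride.

Step 11
Reactants: 16 7-(1-hydroxy-2-methylpropan-2-yl)-4-methyl-6-methylidenebicyclo[3.1.1]hept-3-en-2-ol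
Product: 17 2-methyl-2-(4-methyl-6-methylidene-2-oxobicyclo[3.1.1]hept-3-en-7-yl)propanal
Conditions: Dess–Martin periodinane (3 equiv), NaHCO3, CH2Cl2, rt
Reagents that add atoms: none
Why: Dess–Martin oxidation converts the allylic carbinol into the enone and the neopentyl alcohol into a non-enolisable aldehyde, and the β,γ-methylidene group cannot move into conjugation because C11 is a bridgehead.

Step 12
Reactants: 17 2-methyl-2-(4-methyl-6-methylidene-2-oxobicyclo[3.1.1]hept-3-en-7-yl)propanal; 18 ethynylmagnesium bromide
Product: 19 7-(3-hydroxy-2-methylpent-4-yn-2-yl)-4-methyl-6-methylidenebicyclo[3.1.1]hept-3-en-2-one (both carbinol epimers)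
Conditions: THF, −78 °C; H2O quench
Reagents that add atoms: none
Why: Grignard 1,2-addition of the acetylide goes to the aldehyde, which at −78 °C is far more electrophilic than the hindered conjugated bicyclic ketone, and the new carbinol centre is formed as a mixture that the next step erases.

Step 13
Reactants: 19 7-(3-hydroxy-2-methylpent-4-yn-2-yl)-4-methyl-6-methylidenebicyclo[3.1.1]hept-3-en-2-one
Product: 20 4-methyl-6-methylidene-7-(2-methyl-3-oxopent-4-yn-2-yl)bicyclo[3.1.1]hept-3-en-2-one
Conditions: Dess–Martin periodinane, NaHCO3, CH2Cl2, 0 °C → rt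
Reagents that add atoms: none
Why: Dess–Martin oxidation of the propargylic alcohol gives the terminal ynone and removes the undefined stereocentre of 19.

Step 14
Reactants: 20 4-methyl-6-methylidene-7-(2-methyl-3-oxopent-4-yn-2-yl)bicyclo[3.1.1]hept-3-en-2-one; 21 3-methylbut-2-enoic acid
Product: 22 (1E)-4-methyl-4-(4-methyl-6-methylidene-2-oxobicyclo[3.1.1]hept-3-en-7-yl)-3-oxopent-1-en-1-yl 3-methylbut-2-enoate
Conditions: 1,4-diazabicyclo[2.2.2]octane (10 mol %), CH2Cl2, 0 °C → rt
Reagents that add atoms: none
Why: amine-catalysed conjugate addition of a carboxylic acid to a terminal ynone (through the β-ammonium allenolate) gives the (E)-β-acyloxy enone, while the trisubstituted bicyclic enone and the methylidene group do not react.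

Step 15
Reactants: 22 (1E)-4-methyl-4-(4-methyl-6-methylidene-2-oxobicyclo[3.1.1]hept-3-en-7-yl)-3-oxopent-1-en-1-yl 3-methylbut-2-enoate
Product: 23 9-[(3-methylbut-2-enoyl)oxy]longipin-2-ene-1,7-dione (C9 oxygen on the C11 flank; C10 methyl syn to the enone bridge)
Conditions: Fe(acac)3 (0.5 equiv), PhSiH3 (2.5 equiv), Na2HPO4, EtOH/HOCH2CH2OH (5:1), 0.01 M, Ar, 25 °C
Reagents that add atoms: none
Why: Fe(acac)3 (trivalent iron) and PhSiH3 in ethanol give an iron hydride that transfers a hydrogen atom to the CH2 end of the exocyclic 1,1-disubstituted alkene, which creates the C10 methyl group and a tertiary cyclobutyl radical; this nucleophilic radical adds to C9, the β-carbon of the acyloxy enone, and the C8 α-keto radical is reduced by divalent iron to the enolate and protonated by ethanol, the closest known class being iron-hydride hydrogen-atom-transfer reductive olefin–enone coupling in its intramolecular form, including additions to β-oxygenated enones. The seven-membered ring closes in the 7-endo-trig mode, preferred over 6-exo attack at C8 because only addition at C9 gives the carbonyl-stabilised radical. C10 is controlled by the tether: the chain on C5 points away from the enone bridge, so the C9–C10 bond can form only on that face of the radical and the new methyl group is left syn to the enone bridge. At C9 the (E)-geometry keeps the acyloxy group outside the forming ring, but the closures that put it on the C11 flank (wanted) or on the C4 flank differ only through the distant C1 carbonyl and C3 methyl group, so no strong preference is claimed and 23 is to be separated from its C9 epimer by chromatography. The step needs hydrogen-atom transfer at the methylidene group alone, which the substitution pattern secures, since the other three alkenes are electron-poor or conjugated and react with the metal hydride far more slowly. High dilution suppresses intermolecular addition and the phosphate buffer limits β-elimination of the senecioate from the enolate.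

Step 16
Reactants: 23 9-[(3-methylbut-2-enoyl)oxy]longipin-2-ene-1,7-dione
Product: 24 7-hydroxy-1-oxolongipin-2-en-9-yl 3-methylbut-2-enoate (C7 oxygen on the C4 flank; trans to the C9 ester)
Conditions: NaBH4 (1 equiv), MeOH/CH2Cl2 (1:1), −78 °C
Reagents that add atoms: none
Why: chemoselective borohydride reduction, in which the saturated C7 ketone reacts faster than the conjugated C1 ketone at low temperature, and hydride is expected to add along the axial trajectory of the twist-chair seven-membered ring on the C11 flank, giving the pseudo-equatorial carbinol with oxygen on the C4 flank, trans to the C9 ester.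

Step 17
Reactants: 24 7-hydroxy-1-oxolongipin-2-en-9-yl 3-methylbut-2-enoate; 25 3-methylbutanoyl chloride
Product: 26 7-[(3-methylbutanoyl)oxy]-1-oxolongipin-2-en-9-yl 3-methylbut-2-enoate (CNP0335239.1)
Conditions: pyridine, 4-(dimethylamino)pyridine (cat.), CH2Cl2, 0 °C → rt
Reagents that add atoms: none
Why: nucleophilic-catalysed acylation of the hindered secondary alcohol by the acid chloride forms the isovalerate without touching any stereocentre.

## Compound list

1 | 2,2-dimethylpropane-1,3-diol | OCC(C)(C)CO | starting material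
2 | 3-[(tert-butyldimethylsilyl)oxy]-2,2-dimethylpropan-1-ol | CC(C)(CO)CO[Si](C)(C)C(C)(C)C | intermediate
3 | 3-[(tert-butyldimethylsilyl)oxy]-2,2-dimethylpropanal | CC(C)(C=O)CO[Si](C)(C)C(C)(C)C | intermediate
4 | (triphenylphosphoranylidene)acetaldehyde | O=CC=P(c1ccccc1)(c1ccccc1)c1ccccc1 | starting material
5 | (2E)-5-[(tert-butyldimethylsilyl)oxy]-4,4-dimethylpent-2-enal | O=C/C=C/C(C)(C)CO[Si](C)(C)C(C)(C)C | intermediate
6 | methyl 3-methylbut-2-enoate | COC(=O)C=C(C)C | starting material
7 | tert-butyl[(1-methoxy-3-methylbuta-1,3-dien-1-yl)oxy]dimethylsilane | COC(=CC(C)=C)O[Si](C)(C)C(C)(C)C | intermediate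
8 | methyl (2E,5R,6E)-9-[(tert-butyldimethylsilyl)oxy]-5-hydroxy-3,8,8-trimethylnona-2,6-dienoate | COC(=O)/C=C(\C)C[C@@H](O)/C=C/C(C)(C)CO[Si](C)(C)C(C)(C)C | intermediate
9 | methyl (2E,5R,6E)-5,9-bis[(tert-butyldimethylsilyl)oxy]-3,8,8-trimethylnona-2,6-dienoate | COC(=O)/C=C(\C)C[C@@H](O[Si](C)(C)C(C)(C)C)/C=C/C(C)(C)CO[Si](C)(C)C(C)(C)C | intermediate
10 | (2E,5R,6E)-5,9-bis[(tert-butyldimethylsilyl)oxy]-3,8,8-trimethylnona-2,6-dienoic acid | OC(=O)/C=C(\C)C[C@@H](O[Si](C)(C)C(C)(C)C)/C=C/C(C)(C)CO[Si](C)(C)C(C)(C)C | intermediate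
11 | (2E,5R,6E)-5,9-bis[(tert-butyldimethylsilyl)oxy]-3,8,8-trimethylnona-2,6-dienoyl chloride | ClC(=O)/C=C(\C)C[C@@H](O[Si](C)(C)C(C)(C)C)/C=C/C(C)(C)CO[Si](C)(C)C(C)(C)C | intermediate (not isolated)
12 | (3Z,6E)-5,9-bis[(tert-butyldimethylsilyl)oxy]-3,8,8-trimethylnona-1,3,6-trien-1-one, the vinylketene, silyloxy carbon configured as in 10 | O=C=C/C(C)=C\[C@@H](O[Si](C)(C)C(C)(C)C)/C=C/C(C)(C)CO[Si](C)(C)C(C)(C)C | intermediate (not isolated)
13 | 4-[(tert-butyldimethylsilyl)oxy]-7-{1-[(tert-butyldimethylsilyl)oxy]-2-methylpropan-2-yl}-2-methylbicyclo[3.1.1]hept-2-en-6-one; silyloxy syn to the C6 carbonyl bridge, C7 side chain anti to the C2–C4 bridge, absolute configuration as in the SMILES | O=C1[C@H]2C(C)=C[C@@H](O[Si](C)(C)C(C)(C)C)[C@@H]1[C@H]2C(C)(C)CO[Si](C)(C)C(C)(C)C | intermediate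
14 | methyltriphenylphosphonium bromide | C[P+](c1ccccc1)(c1ccccc1)c1ccccc1.[Br-] | starting material
15 | 4-[(tert-butyldimethylsilyl)oxy]-7-{1-[(tert-butyldimethylsilyl)oxy]-2-methylpropan-2-yl}-2-methyl-6-methylidenebicyclo[3.1.1]hept-2-ene; silyloxy syn to the methylidene bridge, side chain anti to the C2–C4 bridge | C=C1[C@H]2C(C)=C[C@@H](O[Si](C)(C)C(C)(C)C)[C@@H]1[C@H]2C(C)(C)CO[Si](C)(C)C(C)(C)C | intermediate
16 | 7-(1-hydroxy-2-methylpropan-2-yl)-4-methyl-6-methylidenebicyclo[3.1.1]hept-3-en-2-ol; hydroxyl syn to the methylidene bridge, side chain anti to the C2–C4 bridge | C=C1[C@H]2C(C)=C[C@@H](O)[C@@H]1[C@H]2C(C)(C)CO | intermediate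
17 | 2-methyl-2-(4-methyl-6-methylidene-2-oxobicyclo[3.1.1]hept-3-en-7-yl)propanal; side chain anti to the enone bridge | C=C1[C@H]2C(C)=CC(=O)[C@@H]1[C@H]2C(C)(C)C=O | intermediate
18 | ethynylmagnesium bromide | C#C[Mg]Br | starting material
19 | 7-(3-hydroxy-2-methylpent-4-yn-2-yl)-4-methyl-6-methylidenebicyclo[3.1.1]hept-3-en-2-one; side chain anti to the enone bridge, both carbinol epimers | C=C1[C@H]2C(C)=CC(=O)[C@@H]1[C@H]2C(C)(C)C(O)C#C | intermediate
20 | 4-methyl-6-methylidene-7-(2-methyl-3-oxopent-4-yn-2-yl)bicyclo[3.1.1]hept-3-en-2-one; side chain anti to the enone bridge | C=C1[C@H]2C(C)=CC(=O)[C@@H]1[C@H]2C(C)(C)C(=O)C#C | intermediate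
21 | 3-methylbut-2-enoic acid | CC(C)=CC(=O)O | starting material
22 | (1E)-4-methyl-4-(4-methyl-6-methylidene-2-oxobicyclo[3.1.1]hept-3-en-7-yl)-3-oxopent-1-en-1-yl 3-methylbut-2-enoate; methylidene on C6, chain on C7 anti to the enone bridge | C=C1[C@@H]2C(=O)C=C(C)[C@H]1[C@@H]2C(C)(C)C(=O)/C=C/OC(=O)C=C(C)C | intermediate
23 | 9-[(3-methylbut-2-enoyl)oxy]longipin-2-ene-1,7-dione; C9 oxygen on the C11 flank, C10 methyl syn to the enone bridge | CC(C)=CC(=O)O[C@@H]1CC(=O)C(C)(C)[C@@H]2[C@H]3C(=O)C=C(C)[C@@H]2[C@]31C | intermediate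
24 | 7-hydroxy-1-oxolongipin-2-en-9-yl 3-methylbut-2-enoate; C7 hydroxyl on the C4 flank, trans to the C9 ester | CC(C)=CC(=O)O[C@@H]1C[C@@H](O)C(C)(C)[C@@H]2[C@H]3C(=O)C=C(C)[C@@H]2[C@]31C | intermediate
25 | 3-methylbutanoyl chloride | CC(C)CC(=O)Cl | starting material
26 | 7-[(3-methylbutanoyl)oxy]-1-oxolongipin-2-en-9-yl 3-methylbut-2-enoate (CNP0335239.1) | CC(C)=CC(=O)O[C@@H]1C[C@@H](OC(=O)CC(C)C)C(C)(C)[C@@H]2[C@H]3C(=O)C=C(C)[C@@H]2[C@]31C | target

## Step count and risks

Total step count: 17. Longest linear sequence: 16 steps (from 1 through steps 1–3 and 5–17).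

**Step 15 (radical closure).** Three things may go wrong:
- the two faces of the acceptor at C9 are hardly distinguished, so the closure may show little facial selectivity;
- the enolate formed after the addition may lose senecioate by β-elimination;
- the slow seven-membered closure may be outrun by simple reduction of the cyclobutyl radical.

The fallback sets out from 22 and returns at 23. The cyclisation is run as in step 15 and the crude product is not separated; it holds 23, its C9 epimer 9-epi-9-[(3-methylbut-2-enoyl)oxy]longipin-2-ene-1,7-dione F1 and any enone already formed by elimination. DBU in CH2Cl2 removes 3-methylbut-2-enoic acid from both epimers and gives longipina-2,8-diene-1,7-dione F2. Enantioselective conjugate borylation of the less substituted C8=C9 enone (CuCl, NaOtBu, (R)-1-[(S)-2-(diphenylphosphino)ferrocenyl]ethyldicyclohexylphosphine or its mirror image, B2pin2, MeOH, THF) gives 9-(4,4,5,5-tetramethyl-1,3,2-dioxaborolan-2-yl)longipin-2-ene-1,7-dione F3, with boron placed on the C11 flank by the ligand and not by the substrate. NaBO3 oxidation gives 9-hydroxylongipin-2-ene-1,7-dione F4, and 3-methylbut-2-enoyl chloride with pyridine returns 23 as a single C9 epimer.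

**Step 8 (ketene cycloaddition).** The alkene is 1,2-disubstituted, hindered at C5 and inductively deactivated by the allylic silyloxy group. Cycloaddition may therefore be slow relative to dimerisation or a 1,5-hydrogen shift of the vinylketene, and facial discrimination by the silyloxy stereocentre may be modest.

The fallback sets out from 10 and returns at 13. Acid 10 is coupled with dimethylamine (Me2NH·HCl, EDC·HCl, 1-hydroxybenzotriazole, iPr2NEt) to give (2E,5R,6E)-5,9-bis[(tert-butyldimethylsilyl)oxy]-N,N,3,8,8-pentamethylnona-2,6-dienamide F5. Tf2O and 2,4,6-collidine in 1,2-dichloroethane at 80 °C convert it into the more electrophilic vinylketeniminium triflate F6, which undergoes the same intramolecular [2+2] cycloaddition to give the bicyclic cyclobutaniminium triflate F7. Aqueous NaHCO3 hydrolyses F7 to 13.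

**Step 16 (C7 reduction).** Hydride may be delivered to the wrong face of C7, giving the cis-7,9 isomer, or the conjugated C1 ketone may be reduced as well.

The fallback sets out from 23 and returns at 24. A reagent-controlled Corey–Bakshi–Shibata reduction is used ((S)-1-methyl-3,3-diphenyltetrahydro-1H,3H-pyrrolo[1,2-c][1,3,2]oxazaborole, catecholborane, toluene, −78 °C), in which the quaternary C6 and the C8 methylene act as the large and small groups. Reduction of the enone carbonyl is accepted, giving 1,7-dihydroxylongipin-2-en-9-yl 3-methylbut-2-enoate F8. MnO2 in CH2Cl2 then re-oxidises only the allylic alcohol and gives 24.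

## Further compounds

F1 | step 15 | 9-epi-9-[(3-methylbut-2-enoyl)oxy]longipin-2-ene-1,7-dione (C9 oxygen on the C4 flank) | CC(C)=CC(=O)O[C@H]1CC(=O)C(C)(C)[C@@H]2[C@H]3C(=O)C=C(C)[C@@H]2[C@]31C
F2 | step 15 | longipina-2,8-diene-1,7-dione | C1=CC(=O)C(C)(C)[C@@H]2[C@H]3C(=O)C=C(C)[C@@H]2[C@]31C
F3 | step 15 | 9-(4,4,5,5-tetramethyl-1,3,2-dioxaborolan-2-yl)longipin-2-ene-1,7-dione (boron on the C11 flank) | CC4(C)OB(OC4(C)C)[C@@H]1CC(=O)C(C)(C)[C@@H]2[C@H]3C(=O)C=C(C)[C@@H]2[C@]31C
F4 | step 15 | 9-hydroxylongipin-2-ene-1,7-dione (hydroxyl on the C11 flank) | O[C@@H]1CC(=O)C(C)(C)[C@@H]2[C@H]3C(=O)C=C(C)[C@@H]2[C@]31C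
F5 | step 8 | (2E,5R,6E)-5,9-bis[(tert-butyldimethylsilyl)oxy]-N,N,3,8,8-pentamethylnona-2,6-dienamide | CN(C)C(=O)/C=C(\C)C[C@@H](O[Si](C)(C)C(C)(C)C)/C=C/C(C)(C)CO[Si](C)(C)C(C)(C)C
F6 | step 8 | vinylketeniminium triflate derived from F5 | C[N+](C)=C=C/C(C)=C\[C@@H](O[Si](C)(C)C(C)(C)C)/C=C/C(C)(C)CO[Si](C)(C)C(C)(C)C.[O-]S(=O)(=O)C(F)(F)F
F7 | step 8 | N,N-dimethyliminium triflate of 13 | C[N+](C)=C1[C@H]2C(C)=C[C@@H](O[Si](C)(C)C(C)(C)C)[C@@H]1[C@H]2C(C)(C)CO[Si](C)(C)C(C)(C)C.[O-]S(=O)(=O)C(F)(F)F
F8 | step 16 | 1,7-dihydroxylongipin-2-en-9-yl 3-methylbut-2-enoate (C7 hydroxyl on the C4 flank; C1 carbinol as a mixture) | CC(C)=CC(=O)O[C@@H]1C[C@@H](O)C(C)(C)[C@@H]2[C@H]3C(O)C=C(C)[C@@H]2[C@]31C
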